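Numbering: C1 (=CH2), C2, C3 (OAc), C4 (side chain), C5, C6 (CHO), C7, C8, C9, C10 (bridging CHOAc). The route rests on closing C5–C10 by an intramolecular Diels–Alder reaction. The acetoxy carbons C3 and C10 lie 1,4 across the seven-membered ring (C1–C2–C3–C4–C5–C10–C9), so one oxygen can tie them: a dihydropyranone made from (S)-citronellal carries, on C4, a 2-triflyloxy diene (C5=C6–C7=C8). Its addition to the pyranone C9=C10 bond forms the cyclohexene (C5–C10, C8–C9), closes the seven-membered carbocycle as an oxa-bridged ketone and sets C5, C9 and C10 in one operation. Acetolysis of the ether bridge later releases both acetates.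

Key step: step 7

Assumption: the (R)-BINOL–titanium catalyst of step 6 is taken to deliver the diene to the Re face of aldehyde 11, as this catalyst does in related carbonyl additions; if the sense proves opposite, the (S)-ligand is used.

Step 1
Reactants: 1 (S)-citronellal; 2 RAMP, (R)-1-amino-2-(methoxymethyl)pyrrolidine
Product: 3 (E)-RAMP hydrazone of (S)-citronellal
Conditions: neat, 0 °C → rt; then Et2O, MgSO4
Reagents that add atoms: none
Why: Hydrazone condensation of an aldehyde with a 1,1-disubstituted hydrazine, which forms no stereocentre and leaves the (S)-methyl centre C11 untouched.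

Step 2
Reactants: 3 (E)-RAMP hydrazone of (S)-citronellal; 4 2-bromo-N-methoxy-N-methylacetamide
Product: 6 RAMP hydrazone of (3S)-N-methoxy-N-methyl-3-[(2S)-6-methylhept-5-en-2-yl]-4-oxobutanamide, via lithium azaenolate 5 (not isolated)
Conditions: LiN(iPr)2, THF, 0 °C; then 4, −100 °C → rt
Reagents that add atoms: none
Why: Azaenolate alkylation by the RAMP-hydrazone method, in which the chelated azaenolate should be alkylated on the face away from the methoxymethyl arm, so the auxiliary sets C4 independently of C11.

Step 3
Reactants: 6 Weinreb amide hydrazone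
Product: 8 RAMP hydrazone of (2S)-2-[(2S)-6-methylhept-5-en-2-yl]-4-oxohex-5-enal, via magnesium chelate 7 (not isolated)
Conditions: CH2=CHMgBr, THF, −78 → 0 °C; inverse quench into cold aq. NH4Cl
Reagents that add atoms: vinylmagnesium bromide C=C[Mg]Br
Why: Weinreb ketone synthesis, in which the stable magnesium chelate stops the addition at the ketone stage and the hydrazone C=N is inert to the Grignard reagent at this temperature.

Step 4
Reactants: 8 vinyl ketone hydrazone
Product: 10 RAMP hydrazone of (2R,3Z)-2-[(2S)-6-methylhept-5-en-2-yl]-4-(trifluoromethanesulfonyloxy)hexa-3,5-dienal, via potassium dienolate 9 (not isolated)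
Conditions: KN(SiMe3)2, THF, −78 °C (ketone added to base); then PhNTf2, −78 → −20 °C
Reagents that add atoms: N-phenylbis(trifluoromethanesulfonimide) O=S(=O)(N(c1ccccc1)S(=O)(=O)C(F)(F)F)C(F)(F)F
Why: Enolate O-triflation, where the only acidic site is C5, so the cross-conjugated enolate forms regiospecifically and its (Z)-geometry (expected to predominate for a ketone bearing a conjugating vinyl group) gives the diene with C4 trans to C7.

Step 5
Reactants: 10 dienyl triflate hydrazone
Product: 11 (2R,3Z)-2-[(2S)-6-methylhept-5-en-2-yl]-4-(trifluoromethanesulfonyloxy)hexa-3,5-dienal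
Conditions: saturated aq. oxalic acid, Et2O, rt, two phases; used crude
Reagents that add atoms: water O
Why: Base-free two-phase hydrolysis of the hydrazone, which should spare the labile C4 centre (α to the aldehyde and allylic) and returns the auxiliary as its oxalate.

Step 6
Reactants: 11 dienyl triflate aldehyde; 12 (E)-1-methoxy-3-(trimethylsilyloxy)buta-1,3-diene
Product: 14 (2R)-2-[(1R,2Z)-1-[(2S)-6-methylhept-5-en-2-yl]-3-(trifluoromethanesulfonyloxy)penta-2,4-dien-1-yl]-2,3-dihydro-4H-pyran-4-one, via aldol silyl ether 13 (not isolated)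
Conditions: Ti(OiPr)4 (10 mol%), (R)-BINOL (20 mol%), 4 Å MS, Et2O, −20 °C; then CF3CO2H, CH2Cl2, 0 °C
Reagents that add atoms: none
Why: Catalytic asymmetric Mukaiyama aldol addition followed by acid cyclisation with loss of methanol (a formal hetero-Diels–Alder reaction), in which the chiral titanium catalyst should direct attack to the Re face of the aldehyde and so set C3 as R.

Step 7
Reactants: 14 dihydropyranone bearing the (Z)-2-triflyloxy diene
Product: 15 oxa-bridged tricyclic ketone: bicyclo[4.3.1]decane skeleton with a C3–O–C10 ether bridge, C1 ketone, C6 enol triflate (C6=C7) and the C4 side chain anti to the oxygen bridge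
Conditions: toluene (0.01 M), BHT, sealed tube, 170 °C
Reagents that add atoms: none
Why: A concerted, asynchronous [4+2] cycloaddition in which the s-cis diene C5=C6–C7=C8 adds suprafacially to the pyranone C9=C10 bond, C5 to the electrophilic β-carbon C10 and C8 to C9. The closest known reaction type is the type 1 intramolecular Diels–Alder reaction of a 1,6,8-nonatriene with a three-atom tether (here C4–C3–O). It closes the cyclohexene by the [4+2] itself and the oxolane O–C3–C4–C5–C10 in the fused mode, and with these the seven-membered carbocycle, which appears as an 8-oxabicyclo[3.2.1]octan-3-one. C5, C9 and C10 are all controlled by C3 through the tether: the diene reaches only the enone face syn to the C3 substituent, the cis enone gives the cis C9–C10 fusion, and C6 must end endo, leaving the C4 side chain anti to the bridge. The step needs regioselectivity (C5 to C10, not to C9), which the short tether and the polarity of the vinylogous ester secure, and enough reactivity from two moderately activated partners, which intramolecularity and temperature must supply; only the (Z)-enol triflate can cyclise.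

Step 8
Reactants: 15 oxa-bridged tricyclic ketone
Product: 16 C1-methylene analogue of 15 (exocyclic C1=CH2, ether bridge and enol triflate retained)
Conditions: Cp2TiMe2, toluene/THF, 65 °C, dark
Reagents that add atoms: dimethyltitanocene C[Ti](C)(C1C=CC=C1)C1C=CC=C1
Why: Petasis methylenation, whose non-basic titanocene methylidene should convert the ketone to the exocyclic alkene without opening the β-alkoxy ketone or touching the enol triflate.

Step 9
Reactants: 16 oxa-bridged methylene compound
Product: 17 diacetate enol triflate (the target with OTf in place of CHO on C6)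
Conditions: Ac2O, Me3SiOTf (0.2 equiv), 2,6-di-tert-butyl-4-methylpyridine, CH2Cl2, −30 → 0 °C
Reagents that add atoms: acetic anhydride CC(=O)OC(C)=O
Why: Acetolysis of a bridged ether, in which O-acylation gives an acyloxonium ion that acetate should open by SN2 attack at C3 with inversion (the rear of C10 is blocked by the fused cyclohexene), so C10 keeps its oxygen with retention and the trans C3,C10-diacetate results.

Step 10
Reactants: 17 diacetate enol triflate
Product: 18 target, CNP0197379.1
Conditions: Pd(PPh3)4 (5 mol%), LiCl, CO (1 atm), Bu3SnH (slow addition), THF, 50 °C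
Reagents that add atoms: carbon monoxide [C-]#[O+]
Why: Palladium-catalysed reductive carbonylation (formylation) of an enol triflate by oxidative addition to zerovalent palladium, CO insertion and hydride transfer from the tin hydride, which should give the enal with C6=C7 fixed and leave the acetates and other alkenes alone.

Compound list
1 | (S)-citronellal, (3S)-3,7-dimethyloct-6-enal | O=CC[C@@H](C)CCC=C(C)C | starting material
2 | RAMP, (2R)-2-(methoxymethyl)pyrrolidin-1-amine | COC[C@H]1CCCN1N | starting material
3 | (E)-RAMP hydrazone of (S)-citronellal | COC[C@H]1CCCN1/N=C/C[C@@H](C)CCC=C(C)C | intermediate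
4 | 2-bromo-N-methoxy-N-methylacetamide | BrCC(=O)N(C)OC | starting material
5 | lithium azaenolate of 3 | [Li+].COC[C@H]1CCCN1[N-]/C=C/[C@@H](C)CCC=C(C)C | intermediate
6 | RAMP hydrazone of (3S)-N-methoxy-N-methyl-3-[(2S)-6-methylhept-5-en-2-yl]-4-oxobutanamide | COC[C@H]1CCCN1/N=C/[C@@H](CC(=O)N(C)OC)[C@@H](C)CCC=C(C)C | intermediate
7 | bromomagnesium tetrahedral adduct of 6 with the vinyl Grignard reagent | COC[C@H]1CCCN1/N=C/[C@@H](CC(O[Mg]Br)(C=C)N(C)OC)[C@@H](C)CCC=C(C)C | intermediate
8 | RAMP hydrazone of (2S)-2-[(2S)-6-methylhept-5-en-2-yl]-4-oxohex-5-enal | COC[C@H]1CCCN1/N=C/[C@@H](CC(=O)C=C)[C@@H](C)CCC=C(C)C | intermediate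
9 | potassium (Z)-dienolate of 8 | [K+].COC[C@H]1CCCN1/N=C/[C@@H](/C=C(\[O-])C=C)[C@@H](C)CCC=C(C)C | intermediate
10 | RAMP hydrazone of (2R,3Z)-2-[(2S)-6-methylhept-5-en-2-yl]-4-(trifluoromethanesulfonyloxy)hexa-3,5-dienal | COC[C@H]1CCCN1/N=C/[C@@H](/C=C(\OS(=O)(=O)C(F)(F)F)C=C)[C@@H](C)CCC=C(C)C | intermediate
11 | (2R,3Z)-2-[(2S)-6-methylhept-5-en-2-yl]-4-(trifluoromethanesulfonyloxy)hexa-3,5-dienal | O=C[C@@H](/C=C(\OS(=O)(=O)C(F)(F)F)C=C)[C@@H](C)CCC=C(C)C | intermediate
12 | (E)-1-methoxy-3-(trimethylsilyloxy)buta-1,3-diene | CO/C=C/C(=C)O[Si](C)(C)C | starting material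
13 | Mukaiyama aldol adduct: (E)-β-methoxy enone with the (R)-configured C3 trimethylsilyl ether | CO/C=C/C(=O)C[C@@H](O[Si](C)(C)C)[C@@H](/C=C(\OS(=O)(=O)C(F)(F)F)C=C)[C@@H](C)CCC=C(C)C | intermediate
14 | (2R)-2-[(1R,2Z)-1-[(2S)-6-methylhept-5-en-2-yl]-3-(trifluoromethanesulfonyloxy)penta-2,4-dien-1-yl]-2,3-dihydro-4H-pyran-4-one | O=C1C=CO[C@H](C1)[C@@H](/C=C(\OS(=O)(=O)C(F)(F)F)C=C)[C@@H](C)CCC=C(C)C | intermediate
15 | oxa-bridged tricyclic ketone: C3–O–C10 ether bridge, C1 ketone, C6 enol triflate, side chain on C4 anti to the bridge | O=C1C[C@@H]2[C@H]([C@@H](C)CCC=C(C)C)[C@@H]3C(OS(=O)(=O)C(F)(F)F)=CC[C@H]1[C@@H]3O2 | intermediate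
16 | C1-methylene analogue of 15 | C=C1C[C@@H]2[C@H]([C@@H](C)CCC=C(C)C)[C@@H]3C(OS(=O)(=O)C(F)(F)F)=CC[C@H]1[C@@H]3O2 | intermediate
17 | C3,C10-diacetate with C6 enol triflate and C1 exocyclic methylene | C=C1C[C@H](OC(C)=O)[C@H]([C@@H](C)CCC=C(C)C)[C@@H]2C(OS(=O)(=O)C(F)(F)F)=CC[C@H]1[C@@H]2OC(C)=O | intermediate
18 | CNP0197379.1, the bicyclo[4.3.1]decene diacetate enal | C=C1C[C@H](OC(C)=O)[C@H]([C@@H](C)CCC=C(C)C)[C@@H]2C(C=O)=CC[C@H]1[C@@H]2OC(C)=O | target

Total step count: 10. Longest linear sequence: 10 steps from (S)-citronellal.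

Steps most likely to fail

Step 7. The cycloaddition may be too slow, since the diene carries a withdrawing triflate and the dienophile is a vinylogous ester, so thermal decomposition or diene polymerisation could win. The fallback sets out from 14 and activates the dienophile with a removable halogen. Iodination at C9 with I2 and pyridine in CH2Cl2 should give the 5-iodo-dihydropyranone F1, whose 2-halo enone is a more electron-poor dienophile. Heating F1 at a lower temperature should give the C9-iodinated cycloadduct F2, with the same tether-controlled stereochemistry. Bu3SnH with AIBN in benzene then removes the iodine, the cis ring fusion being the only one the tricycle allows, and the route is rejoined at 15.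

Step 9. Ionisation at C3, migration of the exocyclic alkene or acylation of the side-chain alkene may compete with the hindered SN2 opening, eroding the C3 configuration. The fallback sets out from 15 and replaces substitution by elimination and re-oxygenation. Ac2O with BF3·OEt2 at 0 °C should open the β-alkoxy ketone by acylative β-elimination to the cycloheptenone with the C10 acetate in place, F3. Conjugate borylation (CuCl, NaOtBu, 1,2-bis(diphenylphosphino)benzene, B2pin2, MeOH) anti to the C4 side chain should give the C3 boronate F4, and NaBO3·4H2O should oxidise it to the β-hydroxy ketone F5. Methylenation with Zn, CH2Br2 and TiCl4 should give the homoallylic alcohol F6. Mitsunobu esterification (PPh3, DIAD, AcOH) inverts C3 and rejoins the route at 17.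

Step 6. Facial selectivity may be poor if catalyst and the C4 centre are mismatched, and the slow catalysed addition may allow epimerisation of the labile aldehyde. The fallback sets out from 11 and uses a reagent-controlled boron aldol reaction instead. (E)-4-Methoxybut-3-en-2-one is enolised with Et3N and the enantiomer of chlorodiisopinocampheylborane that directs addition to the Re face. Addition of 11 at −78 °C should give the β-hydroxy enone F7, and CF3CO2H in CH2Cl2 should cyclise it with loss of methanol, rejoining the route at 14.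

Further compounds
F1 | step 7 | 5-iodo analogue of 14 (iodine on C9 of the dihydropyranone) | O=C1C(I)=CO[C@H](C1)[C@@H](/C=C(\OS(=O)(=O)C(F)(F)F)C=C)[C@@H](C)CCC=C(C)C
F2 | step 7 | C9-iodo analogue of cycloadduct 15 | O=C1C[C@@H]2[C@H]([C@@H](C)CCC=C(C)C)[C@@H]3C(OS(=O)(=O)C(F)(F)F)=CC[C@@]1(I)[C@@H]3O2
F3 | step 9 | ring-opened cycloheptenone (C1 ketone, C2=C3) with C10 acetate and C6 enol triflate | O=C1C=C[C@H]([C@@H](C)CCC=C(C)C)[C@@H]2C(OS(=O)(=O)C(F)(F)F)=CC[C@H]1[C@@H]2OC(C)=O
F4 | step 9 | C3 pinacol boronate of the C1 ketone, boron anti to the C4 side chain | O=C1C[C@@H](B3OC(C)(C)C(C)(C)O3)[C@H]([C@@H](C)CCC=C(C)C)[C@@H]2C(OS(=O)(=O)C(F)(F)F)=CC[C@H]1[C@@H]2OC(C)=O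
F5 | step 9 | C3 β-hydroxy ketone, hydroxyl anti to the C4 side chain | O=C1C[C@@H](O)[C@H]([C@@H](C)CCC=C(C)C)[C@@H]2C(OS(=O)(=O)C(F)(F)F)=CC[C@H]1[C@@H]2OC(C)=O
F6 | step 9 | C3 homoallylic alcohol with C1 exocyclic methylene (C3 epimer of the alcohol of 17) | C=C1C[C@@H](O)[C@H]([C@@H](C)CCC=C(C)C)[C@@H]2C(OS(=O)(=O)C(F)(F)F)=CC[C@H]1[C@@H]2OC(C)=O
F7 | step 6 | (E)-β-methoxy enone with free (R)-configured C3 hydroxyl (desilylated analogue of 13) | CO/C=C/C(=O)C[C@@H](O)[C@@H](/C=C(\OS(=O)(=O)C(F)(F)F)C=C)[C@@H](C)CCC=C(C)C
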